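**Plan**
1. Retrosynthetic cuts: C12–C13 (Stille) gives West dienynyl stannane 18 and East iodide 35. In 35, the Cα–C8′ bond (Stille of ring-B vinylstannane 27 with α-bromobutenolide 32) and the butenolide ring (Sonogashira/5-exo-dig lactonization of 29 with 30) are cut. In 18, the C8–C9 bond (hydroalkynylation of ethyl but-2-ynoate by alkyne 10) is cut, then ring A at C3–C4.
2. Locants: ring A C1 (CMe2), C2, C3 (CHOH), C4, C5 (CMe), C6; chain C7≡C8, C9–C17; lactone Cγ (=C17), Cβ, Cα; ring B C1′–C6′ with vinyl C7′=C8′.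
3. Enabling feature: in ring A the C3 carbinol is homoallylic to the tetrasubstituted C5=C6 olefin, and C6 carries the C7≡C8 ethynyl group. HO–C3–C4–C5=C6–C7≡C8 is therefore the retron of a vinylogous carbonyl-ene (Prins) closure of an achiral vinylallene (C4=C5–C6=C7=C8) onto a C3 aldehyde.
4. Forward order: ring A is closed first (step 8) and extended to 18. Ring B comes as a carbocycle from (4R,6R)-actinol and gains its oxirane in step 18. The butenolide ring arises in step 23, is joined to ring B (step 24) and last to the West half (step 27), with both hydroxyls free.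
5. Stereochemistry: C3 from the chiral Brønsted acid in step 8; C3′ from actinol; C5′/C6′ from Sharpless epoxidation; E olefins from syn-hydroalkynylation, Takai-type olefinations and stereoretentive couplings; the Z ylidene from anti-oxymetalation in the lactonization.

Key step: step 8

Assumptions: (4R,6R)-actinol (19), the Ohira–Bestmann reagent and the chiral acid of step 8 are bought or made by their published routes. The catalyst enantiomer is fixed in a short screen so that the 3R alcohol results (written below as the S,S acid).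

**Route**

Step 1
Reactants: 1 3,3-dimethyloxolan-2-one
Product: 2 3,3-dimethyloxolan-2-ol (racemic lactol)
Conditions: iBu2AlH (1.1 equiv), CH2Cl2, −78 °C; aq. KNaC4H4O6
Reagents that add atoms: none
Why: Partial reduction of a γ-lactone by iBu2AlH stops at the tetrahedral aluminate at low temperature and should give the lactol.

Step 2
Reactants: 2 3,3-dimethyloxolan-2-ol
Product: 3 3,3-dimethylpent-4-yn-1-ol
Conditions: Ohira–Bestmann reagent (1.3 equiv), K2CO3 (2 equiv), MeOH, 0 °C → rt
Reagents that add atoms: dimethyl (1-diazo-2-oxopropyl)phosphonate, CC(=O)C(=[N+]=[N-])P(=O)(OC)OC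
Why: Seyferth–Gilbert homologation (Ohira–Bestmann variant) of the open hydroxy-aldehyde tautomer; the non-enolisable α-quaternary aldehyde should give the terminal alkyne by 1,2-hydrogen shift of the alkylidene carbene.

Step 3
Reactants: 3 3,3-dimethylpent-4-yn-1-ol
Product: 4 tert-butyl[(3,3-dimethylpent-4-yn-1-yl)oxy]dimethylsilane
Conditions: TBSCl, imidazole, DMF, rt
Reagents that add atoms: tert-butyldimethylsilyl chloride, CC(C)(C)[Si](C)(C)Cl
Why: Standard silylation of a primary alcohol masks the future aldehyde for the organometallic steps.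

Step 4
Reactants: 4 tert-butyl[(3,3-dimethylpent-4-yn-1-yl)oxy]dimethylsilane
Product: 5 6-[(tert-butyldimethylsilyl)oxy]-4,4-dimethylhex-2-yn-1-ol
Conditions: n-BuLi (1.1 equiv), THF, −78 °C; (CH2O)n, −78 °C → rt; H2O
Reagents that add atoms: formaldehyde (as paraformaldehyde), C=O
Why: Hydroxymethylation of a lithium acetylide with formaldehyde is a standard route to primary propargylic alcohols.

Step 5
Reactants: 5 6-[(tert-butyldimethylsilyl)oxy]-4,4-dimethylhex-2-yn-1-ol
Product: 7 tert-butyldimethyl[(3,3,5-trimethyl-4-vinylidenehex-5-en-1-yl)oxy]silane, via propargylic mesylate 6 (not isolated)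
Conditions: n-BuLi (1.0 equiv), THF, −78 °C; MsCl (1.05 equiv); then CH2=C(CH3)MgBr (1.5 equiv), CuBr·SMe2 (10 mol %), LiBr (20 mol %), −78 → 0 °C
Reagents that add atoms: isopropenylmagnesium bromide, CC(=C)[Mg]Br
Why: Copper-catalysed anti-SN2′ substitution of the in situ propargylic mesylate by the vinyl Grignard reagent should place the isopropenyl group on the alkyne carbon and give the 1,1-disubstituted terminal allene (no stereocentre is formed).

Step 6
Reactants: 7 tert-butyldimethyl[(3,3,5-trimethyl-4-vinylidenehex-5-en-1-yl)oxy]silane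
Product: 8 3,3,5-trimethyl-4-vinylidenehex-5-en-1-ol
Conditions: Bu4NF, THF, 0 °C → rt
Reagents that add atoms: none
Why: Fluoride cleavage of the primary silyl ether is neutral towards the vinylallene.

Step 7
Reactants: 8 3,3,5-trimethyl-4-vinylidenehex-5-en-1-ol
Product: 9 3,3,5-trimethyl-4-vinylidenehex-5-enal
Conditions: Dess–Martin periodinane (1.2 equiv), NaHCO3, CH2Cl2, 0 °C
Reagents that add atoms: none
Why: Buffered Dess–Martin oxidation gives the aldehyde without acid that could trigger a racemic cyclization.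

Step 8
Reactants: 9 3,3,5-trimethyl-4-vinylidenehex-5-enal
Product: 10 (1R)-4-ethynyl-3,5,5-trimethylcyclohex-3-en-1-ol
Conditions: (S,S)-3,3′-diaryl-BINOL-derived N-triflyl imidodiphosphorimidate (IDPi) Brønsted acid (5 mol %), 5 Å molecular sieves, CH2Cl2, −40 → −20 °C
Reagents that add atoms: none
Why: Proposed new method: the chiral acid activates the aldehyde of 9, C4 (the isopropenyl CH2) attacks C3 through a chair-like 6-endo-trig transition state (the 6-(2,4) mode of the type-2 carbonyl-ene/Prins cyclization), and the C5 cation so formed is delocalised into the allene (C5–C6–C7, a 1,3-dien-2-yl cation) whose terminal C8–H bonds lie parallel to the empty orbital, so the confined counter-anion removes a C8 proton and the C5=C6 olefin and the C7≡C8 alkyne appear together (a vinylogous carbonyl-ene reaction with 1,4-transposition). The closest known reaction types are the type-2 carbonyl-ene/Prins cyclizations of ω-methallyl aldehydes under confined chiral Brønsted acids and the SE2′ additions of allenylsilanes and allenylstannanes to aldehydes, which likewise turn an allene into an alkyne. The only new stereocentre, C3, is set by the catalyst, which must differentiate the enantiotopic faces of the aldehyde of the achiral substrate. The step needs 6-endo attack through C4 and not 5-endo attack through the central allene carbon C7 (the former is the geometrically favoured closure, and a hetero-Diels–Alder path is excluded because the tether sits on the internal diene carbon), and proton loss at C8 and not at the C5 methyl. Any exocyclic-methylene isomer should be re-protonated by the acid to the same cation and drain to the conjugated enyne, the thermodynamic sink, without touching C3.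

Step 9
Reactants: 10 (1R)-4-ethynyl-3,5,5-trimethylcyclohex-3-en-1-ol; 11 ethyl but-2-ynoate
Product: 12 ethyl (2E)-5-[(4R)-4-hydroxy-2,6,6-trimethylcyclohex-1-en-1-yl]-3-methylpent-2-en-4-ynoate
Conditions: Pd(OAc)2 (3 mol %), tris(2,6-dimethoxyphenyl)phosphine (3 mol %), THF, rt
Reagents that add atoms: none
Why: Palladium-catalysed cross-addition of the terminal alkyne C–H bond across the alkynoate (hydroalkynylation) is a syn addition with the alkynyl group going to the β-carbon, which should give the 9E enynoate only; the free hydroxyl is tolerated.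

Step 10
Reactants: 12 ethyl (2E)-5-[(4R)-4-hydroxy-2,6,6-trimethylcyclohex-1-en-1-yl]-3-methylpent-2-en-4-ynoate
Product: 13 (1R)-4-[(3E)-5-hydroxy-3-methylpent-3-en-1-yn-1-yl]-3,5,5-trimethylcyclohex-3-en-1-ol
Conditions: iBu2AlH (3.5 equiv), CH2Cl2, −78 → 0 °C; aq. KNaC4H4O6
Reagents that add atoms: none
Why: 1,2-Reduction of the enoate by iBu2AlH gives the allylic alcohol without touching the enyne or the olefin geometry.

Step 11
Reactants: 13 (1R)-4-[(3E)-5-hydroxy-3-methylpent-3-en-1-yn-1-yl]-3,5,5-trimethylcyclohex-3-en-1-ol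
Product: 14 (2E)-5-[(4R)-4-hydroxy-2,6,6-trimethylcyclohex-1-en-1-yl]-3-methylpent-2-en-4-ynal
Conditions: MnO2 (20 equiv), CH2Cl2, rt
Reagents that add atoms: none
Why: MnO2 oxidises the primary allylic alcohol chemoselectively and leaves the non-allylic ring carbinol.

Step 12
Reactants: 15 dibromomethane; 16 tributyltin chloride
Product: 17 tributyl(dibromomethyl)stannane
Conditions: LiN(iPr)2, THF/Et2O, −95 °C; then Bu3SnCl, −95 → −40 °C
Reagents that add atoms: none
Why: Deprotonation of dibromomethane and stannylation of the carbenoid anion is the standard preparation of this olefination reagent.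

Step 13
Reactants: 14 (2E)-5-[(4R)-4-hydroxy-2,6,6-trimethylcyclohex-1-en-1-yl]-3-methylpent-2-en-4-ynal; 17 tributyl(dibromomethyl)stannane
Product: 18 (1R)-3,5,5-trimethyl-4-[(3E,5E)-3-methyl-6-(tributylstannyl)hexa-3,5-dien-1-yn-1-yl]cyclohex-3-en-1-ol
Conditions: CrCl2 (8 equiv), LiI (4 equiv), THF/DMF, rt, dark
Reagents that add atoms: none
Why: Takai-type stannyl-olefination: the geminal dichromium carbenoid from 17 adds to the aldehyde and anti-periplanar elimination should give the E vinylstannane; CrCl2 tolerates the free alcohol and the enyne.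

Step 14
Reactants: 19 (4R,6R)-4-hydroxy-2,2,6-trimethylcyclohexan-1-one
Product: 20 (4R,6R)-4-[(tert-butyldimethylsilyl)oxy]-2,2,6-trimethylcyclohexan-1-one
Conditions: TBSCl, imidazole, DMF, rt
Reagents that add atoms: tert-butyldimethylsilyl chloride, CC(C)(C)[Si](C)(C)Cl
Why: Standard silylation of the secondary alcohol; C3′ of the target is already present in this chiral-pool ketone.

Step 15
Reactants: 20 (4R,6R)-4-[(tert-butyldimethylsilyl)oxy]-2,2,6-trimethylcyclohexan-1-one
Product: 21 (4R)-4-[(tert-butyldimethylsilyl)oxy]-2,6,6-trimethylcyclohex-1-en-1-yl trifluoromethanesulfonate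
Conditions: LiN(iPr)2, THF, −78 °C; PhNTf2, −78 °C → rt
Reagents that add atoms: N-phenylbis(trifluoromethanesulfonimide), O=S(=O)(N(c1ccccc1)S(=O)(=O)C(F)(F)F)C(F)(F)F
Why: Only C6 can be enolised (C2 is quaternary), so O-triflation of the lithium enolate gives a single tetrasubstituted enol triflate.

Step 16
Reactants: 21 (4R)-4-[(tert-butyldimethylsilyl)oxy]-2,6,6-trimethylcyclohex-1-en-1-yl trifluoromethanesulfonate
Product: 22 methyl (4R)-4-[(tert-butyldimethylsilyl)oxy]-2,6,6-trimethylcyclohex-1-ene-1-carboxylate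
Conditions: Pd(OAc)2 (5 mol %), PPh3 (10 mol %), CO (1 atm), MeOH, Et3N, DMF, 60 °C
Reagents that add atoms: carbon monoxide, [C-]#[O+]; methanol, CO
Why: Palladium-catalysed methoxycarbonylation of an enol triflate installs C7′ at the ester oxidation level.

Step 17
Reactants: 22 methyl (4R)-4-[(tert-butyldimethylsilyl)oxy]-2,6,6-trimethylcyclohex-1-ene-1-carboxylate
Product: 23 {(4R)-4-[(tert-butyldimethylsilyl)oxy]-2,6,6-trimethylcyclohex-1-en-1-yl}methanol
Conditions: iBu2AlH (2.5 equiv), CH2Cl2, −78 → 0 °C; aq. KNaC4H4O6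
Reagents that add atoms: none
Why: Reduction of the hindered enoate by iBu2AlH to the primary allylic alcohol is routine.

Step 18
Reactants: 23 {(4R)-4-[(tert-butyldimethylsilyl)oxy]-2,6,6-trimethylcyclohex-1-en-1-yl}methanol
Product: 24 {(1R,4S,6R)-4-[(tert-butyldimethylsilyl)oxy]-2,2,6-trimethyl-7-oxabicyclo[4.1.0]heptan-1-yl}methanol
Conditions: Ti(OiPr)4 (20 mol %), D-(−)-diethyl tartrate (24 mol %), t-BuOOH, 4 Å molecular sieves, CH2Cl2, −20 °C
Reagents that add atoms: tert-butyl hydroperoxide, CC(C)(C)OO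
Why: Sharpless asymmetric epoxidation: the D-(−)-tartrate catalyst should deliver oxygen to the face of the tetrasubstituted allylic alcohol anti to the C3′ silyloxy group (reagent control, reinforced by the substrate), setting C5′ (R) and C6′ together.

Step 19
Reactants: 24 {(1R,4S,6R)-4-[(tert-butyldimethylsilyl)oxy]-2,2,6-trimethyl-7-oxabicyclo[4.1.0]heptan-1-yl}methanol
Product: 25 (1S,4S,6R)-4-[(tert-butyldimethylsilyl)oxy]-2,2,6-trimethyl-7-oxabicyclo[4.1.0]heptane-1-carbaldehyde
Conditions: Dess–Martin periodinane (1.3 equiv), NaHCO3, CH2Cl2, rt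
Reagents that add atoms: none
Why: Buffered Dess–Martin oxidation of the neopentyl epoxy alcohol gives the non-enolisable epoxy aldehyde without opening the oxirane.

Step 20
Reactants: 25 (1S,4S,6R)-4-[(tert-butyldimethylsilyl)oxy]-2,2,6-trimethyl-7-oxabicyclo[4.1.0]heptane-1-carbaldehyde; 17 tributyl(dibromomethyl)stannane
Product: 26 tert-butyldimethyl({(1R,3S,6S)-1,5,5-trimethyl-6-[(E)-2-(tributylstannyl)ethenyl]-7-oxabicyclo[4.1.0]heptan-3-yl}oxy)silane
Conditions: CrCl2 (8 equiv), LiI (4 equiv), THF/DMF, rt, dark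
Reagents that add atoms: none
Why: Takai-type stannyl-olefination should give the E vinylstannane directly from the aldehyde; the chromium carbenoid is non-basic and avoids the palladium-hydride chemistry that a propargylic oxirane would not survive.

Step 21
Reactants: 26 tert-butyldimethyl({(1R,3S,6S)-1,5,5-trimethyl-6-[(E)-2-(tributylstannyl)ethenyl]-7-oxabicyclo[4.1.0]heptan-3-yl}oxy)silane
Product: 27 (1R,3S,6S)-1,5,5-trimethyl-6-[(E)-2-(tributylstannyl)ethenyl]-7-oxabicyclo[4.1.0]heptan-3-ol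
Conditions: Bu4NF, THF, rt
Reagents that add atoms: none
Why: Fluoride desilylation is done here, on a robust intermediate, so that no deprotection is needed after the polyene and butenolide are in place.

Step 22
Reactants: 28 propiolic acid
Product: 29 (2E)-2,3-dibromoprop-2-enoic acid
Conditions: Br2 (1.0 equiv), CH2Cl2, 0 °C → rt, dark
Reagents that add atoms: bromine, BrBr
Why: Anti addition of bromine to the alkyne should give the E dibromide, in which the C3 bromide is cis to the carboxyl group.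

Step 23
Reactants: 29 (2E)-2,3-dibromoprop-2-enoic acid; 30 (2E)-3-methylpent-2-en-4-yn-1-ol
Product: 32 (5Z)-3-bromo-5-[(2E)-4-hydroxy-2-methylbut-2-en-1-ylidene]furan-2(5H)-one, via enynoic acid 31 (not isolated)
Conditions: Pd(PPh3)4 (5 mol %), CuI (10 mol %), Et3N (4 equiv), MeCN, rt
Reagents that add atoms: none
Why: Sonogashira coupling at the more reactive C3 bromide, followed by 5-exo-dig anti addition of the carboxylate across the alkyne, should give the Z ylidene butenolide with the α-bromide retained (tandem coupling–lactonization of β-halo-acrylic acids).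

Step 24
Reactants: 32 (5Z)-3-bromo-5-[(2E)-4-hydroxy-2-methylbut-2-en-1-ylidene]furan-2(5H)-one; 27 (1R,3S,6S)-1,5,5-trimethyl-6-[(E)-2-(tributylstannyl)ethenyl]-7-oxabicyclo[4.1.0]heptan-3-ol
Product: 33 (5Z)-5-[(2E)-4-hydroxy-2-methylbut-2-en-1-ylidene]-3-{(E)-2-[(1S,4S,6R)-4-hydroxy-2,2,6-trimethyl-7-oxabicyclo[4.1.0]heptan-1-yl]ethenyl}furan-2(5H)-one
Conditions: Pd2(dba)3 (2.5 mol %), AsPh3 (20 mol %), NMP, rt → 40 °C
Reagents that add atoms: none
Why: Stille coupling at the activated α-bromide proceeds with retention of the vinylstannane geometry and needs no base, which suits the enol lactone and the hindered vinyl oxirane.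

Step 25
Reactants: 33 (5Z)-5-[(2E)-4-hydroxy-2-methylbut-2-en-1-ylidene]-3-{(E)-2-[(1S,4S,6R)-4-hydroxy-2,2,6-trimethyl-7-oxabicyclo[4.1.0]heptan-1-yl]ethenyl}furan-2(5H)-one
Product: 34 (2E)-4-[(2Z)-4-{(E)-2-[(1S,4S,6R)-4-hydroxy-2,2,6-trimethyl-7-oxabicyclo[4.1.0]heptan-1-yl]ethenyl}-5-oxofuran-2(5H)-ylidene]-3-methylbut-2-enal
Conditions: MnO2 (20 equiv), CH2Cl2, rt
Reagents that add atoms: none
Why: MnO2 oxidises only the primary allylic alcohol; the secondary ring-B carbinol is not allylic and should remain.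

Step 26
Reactants: 34 (2E)-4-[(2Z)-4-{(E)-2-[(1S,4S,6R)-4-hydroxy-2,2,6-trimethyl-7-oxabicyclo[4.1.0]heptan-1-yl]ethenyl}-5-oxofuran-2(5H)-ylidene]-3-methylbut-2-enal
Product: 35 (5Z)-3-{(E)-2-[(1S,4S,6R)-4-hydroxy-2,2,6-trimethyl-7-oxabicyclo[4.1.0]heptan-1-yl]ethenyl}-5-[(2E,4E)-5-iodo-2-methylpenta-2,4-dien-1-ylidene]furan-2(5H)-one
Conditions: CrCl2 (8 equiv), CHI3 (3 equiv), THF/1,4-dioxane, 0 °C → rt, dark
Reagents that add atoms: iodoform, IC(I)I
Why: Takai iodo-olefination of the conjugated aldehyde should give the E vinyl iodide under non-basic conditions that spare the lactone and the free alcohol.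

Step 27
Reactants: 35 (5Z)-3-{(E)-2-[(1S,4S,6R)-4-hydroxy-2,2,6-trimethyl-7-oxabicyclo[4.1.0]heptan-1-yl]ethenyl}-5-[(2E,4E)-5-iodo-2-methylpenta-2,4-dien-1-ylidene]furan-2(5H)-one; 18 (1R)-3,5,5-trimethyl-4-[(3E,5E)-3-methyl-6-(tributylstannyl)hexa-3,5-dien-1-yn-1-yl]cyclohex-3-en-1-ol
Product: 36 (5Z)-3-{(E)-2-[(1S,4S,6R)-4-hydroxy-2,2,6-trimethyl-7-oxabicyclo[4.1.0]heptan-1-yl]ethenyl}-5-{(2E,4E,6E,8E)-11-[(4R)-4-hydroxy-2,6,6-trimethylcyclohex-1-en-1-yl]-2,9-dimethylundeca-2,4,6,8-tetraen-10-yn-1-ylidene}furan-2(5H)-one (CNP0180336.1)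
Conditions: Pd2(dba)3 (5 mol %), AsPh3 (40 mol %), DMF/THF, rt, dark, argon
Reagents that add atoms: none
Why: Stille coupling of a dienylstannane with a vinyl iodide forms the C12–C13 bond with retention at both olefins under neutral conditions, so the unprotected target should be obtained directly.

**Compound list**
1 | 3,3-dimethyloxolan-2-one | CC1(C)CCOC1=O | starting material
2 | 3,3-dimethyloxolan-2-ol (racemic) | CC1(C)CCOC1O | intermediate
3 | 3,3-dimethylpent-4-yn-1-ol | C#CC(C)(C)CCO | intermediate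
4 | tert-butyl[(3,3-dimethylpent-4-yn-1-yl)oxy]dimethylsilane | C#CC(C)(C)CCO[Si](C)(C)C(C)(C)C | intermediate
5 | 6-[(tert-butyldimethylsilyl)oxy]-4,4-dimethylhex-2-yn-1-ol | OCC#CC(C)(C)CCO[Si](C)(C)C(C)(C)C | intermediate
6 | 6-[(tert-butyldimethylsilyl)oxy]-4,4-dimethylhex-2-yn-1-yl methanesulfonate | CS(=O)(=O)OCC#CC(C)(C)CCO[Si](C)(C)C(C)(C)C | intermediate (not isolated)
7 | tert-butyldimethyl[(3,3,5-trimethyl-4-vinylidenehex-5-en-1-yl)oxy]silane | C=C=C(C(C)=C)C(C)(C)CCO[Si](C)(C)C(C)(C)C | intermediate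
8 | 3,3,5-trimethyl-4-vinylidenehex-5-en-1-ol | C=C=C(C(C)=C)C(C)(C)CCO | intermediate
9 | 3,3,5-trimethyl-4-vinylidenehex-5-enal | C=C=C(C(C)=C)C(C)(C)CC=O | intermediate
10 | (1R)-4-ethynyl-3,5,5-trimethylcyclohex-3-en-1-ol | CC1=C(C#C)C(C)(C)C[C@H](O)C1 | intermediate
11 | ethyl but-2-ynoate | CC#CC(=O)OCC | starting material
12 | ethyl (2E)-5-[(4R)-4-hydroxy-2,6,6-trimethylcyclohex-1-en-1-yl]-3-methylpent-2-en-4-ynoate | CC1=C(C#C/C(C)=C/C(=O)OCC)C(C)(C)C[C@H](O)C1 | intermediate
13 | (1R)-4-[(3E)-5-hydroxy-3-methylpent-3-en-1-yn-1-yl]-3,5,5-trimethylcyclohex-3-en-1-ol | CC1=C(C#C/C(C)=C/CO)C(C)(C)C[C@H](O)C1 | intermediate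
14 | (2E)-5-[(4R)-4-hydroxy-2,6,6-trimethylcyclohex-1-en-1-yl]-3-methylpent-2-en-4-ynal | CC1=C(C#C/C(C)=C/C=O)C(C)(C)C[C@H](O)C1 | intermediate
15 | dibromomethane | BrCBr | starting material
16 | tributyltin chloride | CCCC[Sn](Cl)(CCCC)CCCC | starting material
17 | tributyl(dibromomethyl)stannane | CCCC[Sn](CCCC)(CCCC)C(Br)Br | intermediate
18 | (1R)-3,5,5-trimethyl-4-[(3E,5E)-3-methyl-6-(tributylstannyl)hexa-3,5-dien-1-yn-1-yl]cyclohex-3-en-1-ol | CC1=C(C#C/C(C)=C/C=C/[Sn](CCCC)(CCCC)CCCC)C(C)(C)C[C@H](O)C1 | intermediate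
19 | (4R,6R)-4-hydroxy-2,2,6-trimethylcyclohexan-1-one | O=C1C(C)(C)C[C@H](O)C[C@H]1C | starting material
20 | (4R,6R)-4-[(tert-butyldimethylsilyl)oxy]-2,2,6-trimethylcyclohexan-1-one | O=C1C(C)(C)C[C@H](O[Si](C)(C)C(C)(C)C)C[C@H]1C | intermediate
21 | (4R)-4-[(tert-butyldimethylsilyl)oxy]-2,6,6-trimethylcyclohex-1-en-1-yl trifluoromethanesulfonate | CC1=C(OS(=O)(=O)C(F)(F)F)C(C)(C)C[C@H](O[Si](C)(C)C(C)(C)C)C1 | intermediate
22 | methyl (4R)-4-[(tert-butyldimethylsilyl)oxy]-2,6,6-trimethylcyclohex-1-ene-1-carboxylate | CC1=C(C(=O)OC)C(C)(C)C[C@H](O[Si](C)(C)C(C)(C)C)C1 | intermediate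
23 | {(4R)-4-[(tert-butyldimethylsilyl)oxy]-2,6,6-trimethylcyclohex-1-en-1-yl}methanol | CC1=C(CO)C(C)(C)C[C@H](O[Si](C)(C)C(C)(C)C)C1 | intermediate
24 | {(1R,4S,6R)-4-[(tert-butyldimethylsilyl)oxy]-2,2,6-trimethyl-7-oxabicyclo[4.1.0]heptan-1-yl}methanol | OC[C@@]12O[C@]1(C)C[C@@H](O[Si](C)(C)C(C)(C)C)CC2(C)C | intermediate
25 | (1S,4S,6R)-4-[(tert-butyldimethylsilyl)oxy]-2,2,6-trimethyl-7-oxabicyclo[4.1.0]heptane-1-carbaldehyde | O=C[C@@]12O[C@]1(C)C[C@@H](O[Si](C)(C)C(C)(C)C)CC2(C)C | intermediate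
26 | tert-butyldimethyl({(1R,3S,6S)-1,5,5-trimethyl-6-[(E)-2-(tributylstannyl)ethenyl]-7-oxabicyclo[4.1.0]heptan-3-yl}oxy)silane | CCCC[Sn](CCCC)(CCCC)/C=C/[C@@]12O[C@]1(C)C[C@@H](O[Si](C)(C)C(C)(C)C)CC2(C)C | intermediate
27 | (1R,3S,6S)-1,5,5-trimethyl-6-[(E)-2-(tributylstannyl)ethenyl]-7-oxabicyclo[4.1.0]heptan-3-ol | CCCC[Sn](CCCC)(CCCC)/C=C/[C@@]12O[C@]1(C)C[C@@H](O)CC2(C)C | intermediate
28 | propiolic acid | C#CC(=O)O | starting material
29 | (2E)-2,3-dibromoprop-2-enoic acid | Br/C=C(/Br)C(=O)O | intermediate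
30 | (2E)-3-methylpent-2-en-4-yn-1-ol | C#C/C(C)=C/CO | starting material
31 | (2E,6E)-2-bromo-8-hydroxy-6-methylocta-2,6-dien-4-ynoic acid | OC/C=C(C)/C#C/C=C(/Br)C(=O)O | intermediate (not isolated)
32 | (5Z)-3-bromo-5-[(2E)-4-hydroxy-2-methylbut-2-en-1-ylidene]furan-2(5H)-one | OC/C=C(C)/C=C1C=C(Br)C(=O)O/1 | intermediate
33 | (5Z)-5-[(2E)-4-hydroxy-2-methylbut-2-en-1-ylidene]-3-{(E)-2-[(1S,4S,6R)-4-hydroxy-2,2,6-trimethyl-7-oxabicyclo[4.1.0]heptan-1-yl]ethenyl}furan-2(5H)-one | OC/C=C(C)/C=C1C=C(/C=C/[C@@]23O[C@]2(C)C[C@@H](O)CC3(C)C)C(=O)O/1 | intermediate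
34 | (2E)-4-[(2Z)-4-{(E)-2-[(1S,4S,6R)-4-hydroxy-2,2,6-trimethyl-7-oxabicyclo[4.1.0]heptan-1-yl]ethenyl}-5-oxofuran-2(5H)-ylidene]-3-methylbut-2-enal | O=C/C=C(C)/C=C1C=C(/C=C/[C@@]23O[C@]2(C)C[C@@H](O)CC3(C)C)C(=O)O/1 | intermediate
35 | (5Z)-3-{(E)-2-[(1S,4S,6R)-4-hydroxy-2,2,6-trimethyl-7-oxabicyclo[4.1.0]heptan-1-yl]ethenyl}-5-[(2E,4E)-5-iodo-2-methylpenta-2,4-dien-1-ylidene]furan-2(5H)-one | I/C=C/C=C(C)/C=C1C=C(/C=C/[C@@]23O[C@]2(C)C[C@@H](O)CC3(C)C)C(=O)O/1 | intermediate
36 | CNP0180336.1 | CC1=C(C#C/C(C)=C/C=C/C=C/C=C(C)/C=C2C=C(/C=C/[C@@]34O[C@]3(C)C[C@@H](O)CC4(C)C)C(=O)O/2)C(C)(C)C[C@H](O)C1 | target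

**Count**
Total steps: 27. Longest linear sequence: 13 steps (steps 1–11, 13, 27).

**Steps most likely to fail**

Step 8 (proposed new method). What may go wrong: proton loss from the C5 methyl without later equilibration, closure through the central allene carbon to a five-membered ring, acid protonation of the vinylallene before carbonyl activation, or weak enantioface discrimination. Fallback with known chemistry: it sets out from enol triflate 21, which has the same configuration at the carbinol carbon as ring A. Sonogashira coupling of 21 with trimethylsilylacetylene (Pd(PPh3)4, CuI, Et3N, DMF) should give tert-butyldimethyl({(1R)-3,5,5-trimethyl-4-[(trimethylsilyl)ethynyl]cyclohex-3-en-1-yl}oxy)silane F1. Treatment of F1 with Bu4NF in THF removes both silyl groups and comes back to the route at 10.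

Step 5. What may go wrong: direct SN2 displacement at the propargylic CH2, or sluggish delivery of the isopropenyl group to the alkyne carbon next to the quaternary centre. Fallback: it sets out from 5, which is converted with methyl chloroformate and pyridine into 6-[(tert-butyldimethylsilyl)oxy]-4,4-dimethylhex-2-yn-1-yl methyl carbonate F2. Decarboxylative coupling of F2 with isopropenylboronic acid pinacol ester under Pd(PPh3)4 in THF at 50 °C proceeds through a σ-allenylpalladium methoxide and reductive elimination in place of an organocopper substitution. It comes back to the route at 7.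

Step 26. What may go wrong: reduction or opening of the vinyl oxirane or the enol lactone by divalent chromium, or incomplete E selectivity in the iodo-olefination. Fallback: a chromium-free Wittig union that sets out from 14. Wittig reaction of 14 with (triphenylphosphoranylidene)acetaldehyde in toluene should give (2E,4E)-7-[(4R)-4-hydroxy-2,6,6-trimethylcyclohex-1-en-1-yl]-5-methylhepta-2,4-dien-6-ynal F3. NaBH4 in MeOH then gives (1R)-4-[(3E,5E)-7-hydroxy-3-methylhepta-3,5-dien-1-yn-1-yl]-3,5,5-trimethylcyclohex-3-en-1-ol F4. PPh3·HBr in MeOH converts F4 into {(2E,4E)-7-[(4R)-4-hydroxy-2,6,6-trimethylcyclohex-1-en-1-yl]-5-methylhepta-2,4-dien-6-yn-1-yl}triphenylphosphonium bromide F5. The ylide of F5 (NaOMe, CH2Cl2/MeOH, 0 °C) is condensed with aldehyde 34, and the new C13=C14 olefin is equilibrated to E with a trace of iodine in diffuse light. This comes back to the route at 36 and bypasses steps 13, 26 and 27.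

**Further compounds**
F1 | step 8 | tert-butyldimethyl({(1R)-3,5,5-trimethyl-4-[(trimethylsilyl)ethynyl]cyclohex-3-en-1-yl}oxy)silane | CC1=C(C#C[Si](C)(C)C)C(C)(C)C[C@H](O[Si](C)(C)C(C)(C)C)C1
F2 | step 5 | 6-[(tert-butyldimethylsilyl)oxy]-4,4-dimethylhex-2-yn-1-yl methyl carbonate | COC(=O)OCC#CC(C)(C)CCO[Si](C)(C)C(C)(C)C
F3 | step 26 | (2E,4E)-7-[(4R)-4-hydroxy-2,6,6-trimethylcyclohex-1-en-1-yl]-5-methylhepta-2,4-dien-6-ynal | CC1=C(C#C/C(C)=C/C=C/C=O)C(C)(C)C[C@H](O)C1
F4 | step 26 | (1R)-4-[(3E,5E)-7-hydroxy-3-methylhepta-3,5-dien-1-yn-1-yl]-3,5,5-trimethylcyclohex-3-en-1-ol | CC1=C(C#C/C(C)=C/C=C/CO)C(C)(C)C[C@H](O)C1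
F5 | step 26 | {(2E,4E)-7-[(4R)-4-hydroxy-2,6,6-trimethylcyclohex-1-en-1-yl]-5-methylhepta-2,4-dien-6-yn-1-yl}triphenylphosphonium bromide | CC1=C(C#C/C(C)=C/C=C/C[P+](c2ccccc2)(c2ccccc2)c2ccccc2)C(C)(C)C[C@H](O)C1.[Br-]
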